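The runs stem from a simulated flask on assumed constants; scatter was added.

Count what is left.

- cedar: D 0.80 M; E 1.6 M; the very flask that is asked about, followed so far
- flask: D 0.80 M; E 1.60 M; time 1.5 h
cedar run (percent of the D charged)

| time / min | X / % |
|---|---|
| 6.00 | 7.5 |
| 10.0 | 9.0 |
| 15.0 | 11.5 |
| 25.0 | 12.2 |
| 40.0 | 12.6 |
| 80.0 | 13.6 |

(readings scatter by 0.3 percentage points)
- beta: change nothing and wait 25 min more
- alpha: at 1.5 h take out 90% of the X then present, then wait 25 min
- gamma: at 1.5 h add D, 50.0% of the amount charged, then wait 25 min
- a species is counted by the D in it: one J or Z or G counts as two
- X taken out counts as made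
- what may be going on: D + X -> G; 2 D -> Z; 2 D -> J; D -> Q; D + E -> X
- additions bring no volume worth counting
- X, in percent of the D first charged, at 1.5 h
- the remedy with the largest gain of X, or "none" below 2 percentage points (beta / alpha / gamma / none)
- X present, with what was taken out counted in, in percent of the D first charged, after beta
- X present, with what was taken out counted in, in percent of the D first charged, after alpha

In the cedar flask I work with f, the fraction of D left, which is c_D over its charged value. E stands at twice c_D at the start, so I take D as the limiting reagent and treat the making of X as pseudo-first-order in D. The first reading gives a start slope of 0.0125 min⁻¹ of the charge, and this chord is a reading with its scatter. The curve then bends towards a level near 13.6%. I define the lifetime τ as that level divided by the start slope, 10.9 min, which is the time at which the starting tangent meets the level. That knee falls later than the reading at 10.0 min and earlier than the one at 15.0 min, where the readings do bend. Between 40.0 min and 80.0 min the slope reads 2.50 × 10⁻⁴ min⁻¹, or 2.00% of the start slope. Carried on at that slope, X reaches 13.9% at 1.5 h.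

If f falls as exp(−t/τ), the cedar flask has 0.0256% of its D at 1.5 h. This is an estimate and not a bound, because τ is read from the curve of X. It stands below the threshold of 2 percentage points, so I expect neither beta nor alpha to reach that threshold. This curve does not tell me what fresh D yields beside the X already there, so gamma stays open, but my reckoning points to none.

The forecast gives 13.8%, 14.3% after beta, 16.3% after alpha and best alpha, on the ground that “Removing X reopens the driving force”, which parts from my none.

The flask gives 13.6% and best none, with X at 13.6% after beta and 13.7% after alpha, and with gains of 0.013 points for beta, 0.093 points for alpha and 0.82 points for gamma.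

    D + X → G (k = 0.130 M⁻¹ min⁻¹)
    2 D → Z (k = 2.10 × 10⁻⁵ M⁻¹ min⁻¹)
    2 D → J (k = 0.00750 M⁻¹ min⁻¹)
    D → Q (k = 0.0290 min⁻¹)
    D + E → X (k = 0.0120 M⁻¹ min⁻¹)

At 90.0 min the flask holds 0.420% of its D, more than my 0.0256% but less than the threshold of 2 points. The lifetime also carries to the neighbour flask with 0.96 M of E. Its start slope scaled by E, multiplied by the same τ of 10.9 min, gives 8.16%, and that neighbour flask stands at 8.49%.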